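**Retrosynthetic overview**
1. The target comes from protected lactone 32 by ketal hydrolysis and desilylation. The C3–C(sp2) bond of the right-hand dienyl chain is cut to the zinc enolate of lactone 18 and dienyl iodide 29 (Pd-catalysed α-alkenylation, anti to the C4 methyl).
2. Lactone 18 is cut at the central bond of the left diene (Suzuki coupling) into lactone iodoalkene 9 and alkenylboronate 17 (stereocentre from an Evans hydroxymethylation). Iodide 29 comes from an Evans syn-aldol of iododienal 22.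
3. Iodoalkene 9 comes from hydroxymethyl lactone 5 by oxidation, alkyne homologation and Zr-catalysed methylalumination–iodination.
4. The only ring is the γ-lactone (O1, C2, C3, C4, C5). With its trans C4 methyl and one-carbon branch on C5 it equals C2–C6 of a 3,4-dideoxyhexose. It is made first, from levoglucosenone, by methyl addition anti to the anhydro bridge and Baeyer–Villiger excision of the anomeric carbon (2 → 5).

Key step: step 2

Assumption: (E)-pent-2-en-4-yn-1-ol, (R)-4-benzyloxazolidin-2-one and its N-propanoyl derivative are taken as catalogue compounds.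

**Route**

Step 1
Reactants: 1 levoglucosenone
Product: 2 (1S,2S,5R)-2-methyl-6,8-dioxabicyclo[3.2.1]octan-4-one
Conditions: MeMgBr, CuI (10 mol %), THF, −78 → −40 °C; aq. NH4Cl
Reagents that add atoms: methylmagnesium bromide, C[Mg]Br
Why: Copper-catalysed conjugate addition of the Grignard reagent; the 1,6-anhydro bridge shields one face of the enone, so methyl adds to C2 from the opposite face and sets it as S.

Step 2
Reactants: 2 (1S,2S,5R)-2-methyl-6,8-dioxabicyclo[3.2.1]octan-4-one
Product: 5 (4S,5S)-5-(hydroxymethyl)-4-methyloxolan-2-one, via ring-expanded lactone 3 (not isolated), via formate ester 4 (not isolated)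
Conditions: 30% aq. H2O2 (1.2 equiv), H2O, 50 °C; then Amberlyst 15, H2O, 50 °C
Reagents that add atoms: none
Why: H2O2 adds to the ketone of 2, which the adjacent acetal activates, and the Criegee adduct rearranges with migration of the acetal carbon C5 to oxygen (Baeyer–Villiger oxidation), cleaving the C4–C5 bond to give acyloxy acetal 3. The closest known reaction is the peroxide oxidation of dihydrolevoglucosenone and its 4-substituted congeners to 5-(hydroxymethyl) γ-butyrolactones. Under acid the orthoformate-type carbon of 3 is released as the former pyranose oxygen O8 acylates at the ester carbonyl, closing the γ-lactone (O1–C2 bond) by a 5-exo-trig acyl transfer; the old anomeric carbon is left as formate 4, which the acid resin hydrolyses to 5 and formic acid. No stereocentre is created: C4 and C5 of the lactone are C2 and C1 of 2 and take no part in bond breaking. The step needs migration of the acetal carbon in preference to the C3 methylene, which the two oxygen substituents on C5 secure by stabilising the developing positive charge; no other oxidisable group is present.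

Step 3
Reactants: 5 (4S,5S)-5-(hydroxymethyl)-4-methyloxolan-2-one
Product: 6 (2S,3S)-3-methyl-5-oxooxolane-2-carbaldehyde
Conditions: Dess–Martin periodinane, CH2Cl2, 0 °C → rt; used crude
Reagents that add atoms: none
Why: Dess–Martin oxidation of the primary alcohol under neutral conditions gives the α-acyloxy aldehyde without touching the lactone or the C5 stereocentre.

Step 4
Reactants: 6 (2S,3S)-3-methyl-5-oxooxolane-2-carbaldehyde
Product: 7 (4S,5S)-5-ethynyl-4-methyloxolan-2-one
Conditions: dimethyl (1-diazo-2-oxopropyl)phosphonate, K2CO3, MeOH, 0 °C; then p-TsOH (cat.), CH2Cl2, rt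
Reagents that add atoms: dimethyl (1-diazo-2-oxopropyl)phosphonate, COP(=O)(OC)C(=[N+]=[N-])C(C)=O
Why: Seyferth–Gilbert homologation with the Ohira–Bestmann reagent turns the aldehyde into the terminal alkyne at 0 °C; the acid treatment re-closes any lactone opened by methanol, and C5 keeps the thermodynamically preferred trans relation to the C4 methyl.

Step 5
Reactants: 7 (4S,5S)-5-ethynyl-4-methyloxolan-2-one
Product: 9 (4S,5S)-5-[(E)-1-iodoprop-1-en-2-yl]-4-methyloxolan-2-one, via alkenylalane 8 (not isolated)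
Conditions: Me3Al (3 equiv), Cp2ZrCl2 (0.25 equiv), H2O (1 equiv), CH2Cl2, −25 → 0 °C; then I2, THF, −25 °C
Reagents that add atoms: trimethylaluminium, C[Al](C)C; iodine, II
Why: Negishi zirconium-catalysed methylalumination adds Me and Al syn across the terminal alkyne with Al on the terminal carbon, and iodinolysis with retention gives the E-iodoalkene; Me3Al should not add to an ester carbonyl at this temperature, and the alane is 1,3 to the C5–O bond, so β-elimination cannot occur.

Step 6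
Reactants: 10 (R)-4-benzyloxazolidin-2-one
Product: 11 (R)-4-benzyl-3-hexanoyloxazolidin-2-one
Conditions: hexanoyl chloride, Et3N, DMAP (cat.), CH2Cl2, 0 °C → rt
Reagents that add atoms: hexanoyl chloride, CCCCCC(=O)Cl
Why: DMAP-catalysed N-acylation of the oxazolidinone with the acid chloride.

Step 7
Reactants: 11 (R)-4-benzyl-3-hexanoyloxazolidin-2-one
Product: 13 (R)-4-benzyl-3-[(S)-2-(hydroxymethyl)hexanoyl]oxazolidin-2-one, via titanium enolate 12 (not isolated)
Conditions: TiCl4, i-Pr2NEt, CH2Cl2, 0 °C; then 1,3,5-trioxane, TiCl4, 0 °C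
Reagents that add atoms: 1,3,5-trioxane, C1OCOCO1
Why: Evans titanium-enolate hydroxymethylation: the chelated Z-enolate is attacked by TiCl4-activated formaldehyde on the face opposite the benzyl group, which sets the new stereocentre as S.

Step 8
Reactants: 13 (R)-4-benzyl-3-[(S)-2-(hydroxymethyl)hexanoyl]oxazolidin-2-one
Product: 14 (R)-4-benzyl-3-[(S)-2-({[tert-butyl(dimethyl)silyl]oxy}methyl)hexanoyl]oxazolidin-2-one
Conditions: TBSCl, imidazole, CH2Cl2, rt
Reagents that add atoms: tert-butyldimethylsilyl chloride, CC(C)(C)[Si](C)(C)Cl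
Why: Silylation of the primary alcohol keeps the two CH2O arms distinct once the auxiliary is removed.

Step 9
Reactants: 14 (R)-4-benzyl-3-[(S)-2-({[tert-butyl(dimethyl)silyl]oxy}methyl)hexanoyl]oxazolidin-2-one
Product: 15 (R)-2-({[tert-butyl(dimethyl)silyl]oxy}methyl)hexan-1-ol
Conditions: LiBH4, MeOH (1 equiv), THF, 0 °C
Reagents that add atoms: none
Why: Reductive cleavage of the N-acyloxazolidinone with LiBH4 gives the primary alcohol and returns the auxiliary; the conditions should neither enolise the stereocentre nor move the silyl group.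

Step 10
Reactants: 15 (R)-2-({[tert-butyl(dimethyl)silyl]oxy}methyl)hexan-1-ol
Product: 16 (S)-2-({[tert-butyl(dimethyl)silyl]oxy}methyl)hexanal
Conditions: Dess–Martin periodinane, pyridine, CH2Cl2, 0 °C; used at once
Reagents that add atoms: none
Why: Dess–Martin oxidation under buffered, non-basic conditions gives the α-branched aldehyde with minimal risk of epimerisation.

Step 11
Reactants: 16 (S)-2-({[tert-butyl(dimethyl)silyl]oxy}methyl)hexanal
Product: 17 tert-butyl(dimethyl){[(2R,3E)-2-butyl-4-(4,4,5,5-tetramethyl-1,3,2-dioxaborolan-2-yl)but-3-enyl]oxy}silane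
Conditions: Cl2CHBpin, CrCl2, LiI, THF, rt
Reagents that add atoms: 2-(dichloromethyl)-4,4,5,5-tetramethyl-1,3,2-dioxaborolane, ClC(Cl)B1OC(C)(C)C(C)(C)O1
Why: Takai–Utimoto boryl-olefination: the geminal dichromium reagent converts the aldehyde into the E-alkenylboronate under non-basic conditions that should leave the α-stereocentre intact.

Step 12
Reactants: 9 (4S,5S)-5-[(E)-1-iodoprop-1-en-2-yl]-4-methyloxolan-2-one; 17 tert-butyl(dimethyl){[(2R,3E)-2-butyl-4-(4,4,5,5-tetramethyl-1,3,2-dioxaborolan-2-yl)but-3-enyl]oxy}silane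
Product: 18 (4S,5S)-5-[(2E,4E,6R)-6-({[tert-butyl(dimethyl)silyl]oxy}methyl)deca-2,4-dien-2-yl]-4-methyloxolan-2-one
Conditions: PdCl2(dppf) (5 mol %), AsPh3, Cs2CO3, DMF/H2O, rt
Reagents that add atoms: none
Why: Suzuki–Miyaura alkenyl–alkenyl coupling with retention at both partners gives the E,E-diene; oxidative addition into the C–I bond should outpace ionisation of the allylic C5–O bond, and the carbonate base is mild enough for the lactone.

Step 13
Reactants: 19 (E)-pent-2-en-4-yn-1-ol
Product: 21 (2E,4E)-5-iodo-4-methylpenta-2,4-dien-1-ol, via alkenylalane 20 (not isolated)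
Conditions: Me3Al (3 equiv), Cp2ZrCl2 (0.25 equiv), ClCH2CH2Cl, 0 °C → rt; then I2, THF, −30 °C
Reagents that add atoms: trimethylaluminium, C[Al](C)C; iodine, II
Why: Negishi zirconium-catalysed methylalumination of the enynol (syn addition, Al terminal) followed by iodinolysis gives the E,E-iododienol.

Step 14
Reactants: 21 (2E,4E)-5-iodo-4-methylpenta-2,4-dien-1-ol
Product: 22 (2E,4E)-5-iodo-4-methylpenta-2,4-dienal
Conditions: MnO2, CH2Cl2, rt
Reagents that add atoms: none
Why: MnO2 oxidation of the allylic alcohol to the dienal.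

Step 15
Reactants: 23 (R)-4-benzyl-3-propanoyloxazolidin-2-one; 22 (2E,4E)-5-iodo-4-methylpenta-2,4-dienal
Product: 25 (R)-4-benzyl-3-[(2R,3S,4E,6E)-3-hydroxy-7-iodo-2,6-dimethylhepta-4,6-dienoyl]oxazolidin-2-one, via boron enolate 24 (not isolated)
Conditions: Bu2BOTf, Et3N, CH2Cl2, −78 → 0 °C; 22, −78 → 0 °C; then pH 7 buffer, MeOH, 30% H2O2, 0 °C
Reagents that add atoms: none
Why: Evans syn-aldol: the Z-boron enolate reacts through a Zimmerman–Traxler chair on the face opposite the benzyl group, setting C2 as R and C3 as S (syn).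

Step 16
Reactants: 25 (R)-4-benzyl-3-[(2R,3S,4E,6E)-3-hydroxy-7-iodo-2,6-dimethylhepta-4,6-dienoyl]oxazolidin-2-one
Product: 26 (2R,3S,4E,6E)-3-hydroxy-7-iodo-N-methoxy-N,2,6-trimethylhepta-4,6-dienamide
Conditions: MeNHOMe·HCl, Me3Al, THF/CH2Cl2, −20 → 0 °C
Reagents that add atoms: N,O-dimethylhydroxylamine hydrochloride, CNOC.Cl
Why: Aluminium-amide transamidation of the imide to the Weinreb amide, assisted by the free β-hydroxyl, with release of the auxiliary.

Step 17
Reactants: 26 (2R,3S,4E,6E)-3-hydroxy-7-iodo-N-methoxy-N,2,6-trimethylhepta-4,6-dienamide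
Product: 27 (2R,3S,4E,6E)-3-{[tert-butyl(dimethyl)silyl]oxy}-7-iodo-N-methoxy-N,2,6-trimethylhepta-4,6-dienamide
Conditions: TBSOTf, 2,6-lutidine, CH2Cl2, −78 °C
Reagents that add atoms: tert-butyldimethylsilyl trifluoromethanesulfonate, CC(C)(C)[Si](C)(C)OS(=O)(=O)C(F)(F)F
Why: Silylation of the secondary allylic alcohol with the silyl triflate and a hindered base.

Step 18
Reactants: 27 (2R,3S,4E,6E)-3-{[tert-butyl(dimethyl)silyl]oxy}-7-iodo-N-methoxy-N,2,6-trimethylhepta-4,6-dienamide
Product: 28 (3R,4S,5E,7E)-4-{[tert-butyl(dimethyl)silyl]oxy}-8-iodo-3,7-dimethylocta-5,7-dien-2-one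
Conditions: MeMgBr, THF, 0 °C; aq. NH4Cl
Reagents that add atoms: methylmagnesium bromide, C[Mg]Br
Why: Grignard addition to the Weinreb amide stops at the chelated tetrahedral adduct and gives the methyl ketone on work-up; MeMgBr should not exchange with the alkenyl iodide at 0 °C.

Step 19
Reactants: 28 (3R,4S,5E,7E)-4-{[tert-butyl(dimethyl)silyl]oxy}-8-iodo-3,7-dimethylocta-5,7-dien-2-one
Product: 29 tert-butyl{[(1E,3E,5S,6R)-1-iodo-7,7-dimethoxy-2,6-dimethylocta-1,3-dien-5-yl]oxy}dimethylsilane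
Conditions: MeOSiMe3, TMSOTf (cat.), CH2Cl2, −78 °C; Et3N quench
Reagents that add atoms: methoxytrimethylsilane, CO[Si](C)(C)C
Why: Noyori ketalisation masks the ketone at low temperature without enolising the adjacent stereocentre, so that the zinc enolate of step 20 cannot add to it in a Reformatsky manner.

Step 20
Reactants: 18 (4S,5S)-5-[(2E,4E,6R)-6-({[tert-butyl(dimethyl)silyl]oxy}methyl)deca-2,4-dien-2-yl]-4-methyloxolan-2-one; 29 tert-butyl{[(1E,3E,5S,6R)-1-iodo-7,7-dimethoxy-2,6-dimethylocta-1,3-dien-5-yl]oxy}dimethylsilane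
Product: 32 (3S,4S,5S)-5-[(2E,4E,6R)-6-({[tert-butyl(dimethyl)silyl]oxy}methyl)deca-2,4-dien-2-yl]-3-[(1E,3E,5S,6R)-5-{[tert-butyl(dimethyl)silyl]oxy}-7,7-dimethoxy-2,6-dimethylocta-1,3-dienyl]-4-methyloxolan-2-one, via lithium enolate 30 (not isolated), via zinc enolate 31 (not isolated)
Conditions: LiN(SiMe3)2, THF, −78 °C; ZnCl2, −78 °C → rt; then 29 (1.2 equiv), Pd(dba)2 (5 mol %), P(t-Bu)3 (5 mol %), THF, rt; pH 7 buffer
Reagents that add atoms: none
Why: Palladium-catalysed α-alkenylation of an ester zinc enolate (Negishi-type coupling of a Reformatsky-type reagent with an alkenyl iodide) forms the C3–C(sp2) bond with retention of alkene geometry on the enolate face anti to the C4 methyl, giving the 3,4-trans lactone, which is also the more stable epimer; the weakly basic zinc enolate limits proton transfer from the product and migration of its double bond.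

Step 21
Reactants: 32 the bis-silyl dimethyl ketal from step 20
Product: 33 (3S,4S,5S)-5-[(2E,4E,6R)-6-({[tert-butyl(dimethyl)silyl]oxy}methyl)deca-2,4-dien-2-yl]-3-[(1E,3E,5S,6R)-5-{[tert-butyl(dimethyl)silyl]oxy}-2,6-dimethyl-7-oxoocta-1,3-dienyl]-4-methyloxolan-2-one
Conditions: PPTS (cat.), acetone/H2O, rt
Reagents that add atoms: water, O
Why: Mild acid-catalysed hydrolysis of the dimethyl ketal frees the ketone while the silyl ether on the neighbouring carbinol still guards against β-elimination.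

Step 22
Reactants: 33 the bis-silyl ketone from step 21
Product: 34 CNP0187795.2, (3S,4S,5S)-5-[(2E,4E,6R)-6-(hydroxymethyl)deca-2,4-dien-2-yl]-3-[(1E,3E,5S,6R)-5-hydroxy-2,6-dimethyl-7-oxoocta-1,3-dienyl]-4-methyloxolan-2-one
Conditions: HF·pyridine, pyridine, THF, 0 °C → rt
Reagents that add atoms: none
Why: Fluoride cleavage of both silyl ethers under buffered, slightly acidic conditions avoids retro-aldol, β-elimination and base-induced migration of the C3 alkene into conjugation.

**Compound list**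
1 | levoglucosenone, (1S,5R)-6,8-dioxabicyclo[3.2.1]oct-2-en-4-one | O1C[C@H]2O[C@@H]1C(=O)C=C2 | starting material
2 | (1S,2S,5R)-2-methyl-6,8-dioxabicyclo[3.2.1]octan-4-one | O1C[C@H]2O[C@@H]1C(=O)C[C@@H]2C | intermediate
3 | (1R,5S,6S)-5-methyl-2,8,9-trioxabicyclo[4.2.1]nonan-3-one (ring-expanded lactone) | O1C[C@H]2O[C@@H]1OC(=O)C[C@@H]2C | intermediate
4 | [(2S,3S)-3-methyl-5-oxooxolan-2-yl]methyl formate | O=COC[C@H]1OC(=O)C[C@@H]1C | intermediate
5 | (4S,5S)-5-(hydroxymethyl)-4-methyloxolan-2-one | OC[C@H]1OC(=O)C[C@@H]1C | intermediate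
6 | (2S,3S)-3-methyl-5-oxooxolane-2-carbaldehyde | O=C[C@H]1OC(=O)C[C@@H]1C | intermediate
7 | (4S,5S)-5-ethynyl-4-methyloxolan-2-one | C#C[C@H]1OC(=O)C[C@@H]1C | intermediate
8 | dimethyl{(E)-2-[(2S,3S)-3-methyl-5-oxooxolan-2-yl]prop-1-enyl}alane | C[Al](C)/C=C(\C)[C@H]1OC(=O)C[C@@H]1C | intermediate
9 | (4S,5S)-5-[(E)-1-iodoprop-1-en-2-yl]-4-methyloxolan-2-one | I/C=C(\C)[C@H]1OC(=O)C[C@@H]1C | intermediate
10 | (R)-4-benzyloxazolidin-2-one | O=C1N[C@H](Cc2ccccc2)CO1 | starting material
11 | (R)-4-benzyl-3-hexanoyloxazolidin-2-one | CCCCCC(=O)N1[C@H](Cc2ccccc2)COC1=O | intermediate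
12 | trichlorotitanium (Z)-enolate of 11 | Cl[Ti](Cl)(Cl)O/C(=C\CCCC)N1[C@H](Cc2ccccc2)COC1=O | intermediate
13 | (R)-4-benzyl-3-[(S)-2-(hydroxymethyl)hexanoyl]oxazolidin-2-one | CCCC[C@@H](CO)C(=O)N1[C@H](Cc2ccccc2)COC1=O | intermediate
14 | (R)-4-benzyl-3-[(S)-2-({[tert-butyl(dimethyl)silyl]oxy}methyl)hexanoyl]oxazolidin-2-one | CCCC[C@@H](CO[Si](C)(C)C(C)(C)C)C(=O)N1[C@H](Cc2ccccc2)COC1=O | intermediate
15 | (R)-2-({[tert-butyl(dimethyl)silyl]oxy}methyl)hexan-1-ol | CCCC[C@@H](CO[Si](C)(C)C(C)(C)C)CO | intermediate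
16 | (S)-2-({[tert-butyl(dimethyl)silyl]oxy}methyl)hexanal | CCCC[C@@H](CO[Si](C)(C)C(C)(C)C)C=O | intermediate
17 | tert-butyl(dimethyl){[(2R,3E)-2-butyl-4-(4,4,5,5-tetramethyl-1,3,2-dioxaborolan-2-yl)but-3-enyl]oxy}silane | CCCC[C@@H](CO[Si](C)(C)C(C)(C)C)/C=C/B1OC(C)(C)C(C)(C)O1 | intermediate
18 | (4S,5S)-5-[(2E,4E,6R)-6-({[tert-butyl(dimethyl)silyl]oxy}methyl)deca-2,4-dien-2-yl]-4-methyloxolan-2-one | CCCC[C@@H](CO[Si](C)(C)C(C)(C)C)/C=C/C=C(\C)[C@H]1OC(=O)C[C@@H]1C | intermediate
19 | (E)-pent-2-en-4-yn-1-ol | OC/C=C/C#C | starting material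
20 | dimethylaluminium alkoxide of (2E,4E)-5-(dimethylalumanyl)-4-methylpenta-2,4-dien-1-ol | C[Al](C)OC/C=C/C(C)=C/[Al](C)C | intermediate
21 | (2E,4E)-5-iodo-4-methylpenta-2,4-dien-1-ol | OC/C=C/C(C)=C/I | intermediate
22 | (2E,4E)-5-iodo-4-methylpenta-2,4-dienal | O=C/C=C/C(C)=C/I | intermediate
23 | (R)-4-benzyl-3-propanoyloxazolidin-2-one | CCC(=O)N1[C@H](Cc2ccccc2)COC1=O | starting material
24 | dibutylboron (Z)-enolate of 23 | CCCCB(CCCC)O/C(=C\C)N1[C@H](Cc2ccccc2)COC1=O | intermediate
25 | (R)-4-benzyl-3-[(2R,3S,4E,6E)-3-hydroxy-7-iodo-2,6-dimethylhepta-4,6-dienoyl]oxazolidin-2-one | I/C=C(C)/C=C/[C@H](O)[C@@H](C)C(=O)N1[C@H](Cc2ccccc2)COC1=O | intermediate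
26 | (2R,3S,4E,6E)-3-hydroxy-7-iodo-N-methoxy-N,2,6-trimethylhepta-4,6-dienamide | I/C=C(C)/C=C/[C@H](O)[C@@H](C)C(=O)N(C)OC | intermediate
27 | (2R,3S,4E,6E)-3-{[tert-butyl(dimethyl)silyl]oxy}-7-iodo-N-methoxy-N,2,6-trimethylhepta-4,6-dienamide | I/C=C(C)/C=C/[C@H](O[Si](C)(C)C(C)(C)C)[C@@H](C)C(=O)N(C)OC | intermediate
28 | (3R,4S,5E,7E)-4-{[tert-butyl(dimethyl)silyl]oxy}-8-iodo-3,7-dimethylocta-5,7-dien-2-one | I/C=C(C)/C=C/[C@H](O[Si](C)(C)C(C)(C)C)[C@@H](C)C(C)=O | intermediate
29 | tert-butyl{[(1E,3E,5S,6R)-1-iodo-7,7-dimethoxy-2,6-dimethylocta-1,3-dien-5-yl]oxy}dimethylsilane | I/C=C(C)/C=C/[C@H](O[Si](C)(C)C(C)(C)C)[C@@H](C)C(C)(OC)OC | intermediate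
30 | lithium enolate of 18 | CCCC[C@@H](CO[Si](C)(C)C(C)(C)C)/C=C/C=C(\C)[C@H]1OC(O[Li])=C[C@@H]1C | intermediate
31 | chlorozinc enolate of 18 | CCCC[C@@H](CO[Si](C)(C)C(C)(C)C)/C=C/C=C(\C)[C@H]1OC(O[Zn]Cl)=C[C@@H]1C | intermediate
32 | (3S,4S,5S)-5-[(2E,4E,6R)-6-({[tert-butyl(dimethyl)silyl]oxy}methyl)deca-2,4-dien-2-yl]-3-[(1E,3E,5S,6R)-5-{[tert-butyl(dimethyl)silyl]oxy}-7,7-dimethoxy-2,6-dimethylocta-1,3-dienyl]-4-methyloxolan-2-one | CCCC[C@@H](CO[Si](C)(C)C(C)(C)C)/C=C/C=C(\C)[C@H]1OC(=O)[C@@H](/C=C(C)/C=C/[C@H](O[Si](C)(C)C(C)(C)C)[C@@H](C)C(C)(OC)OC)[C@@H]1C | intermediate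
33 | (3S,4S,5S)-5-[(2E,4E,6R)-6-({[tert-butyl(dimethyl)silyl]oxy}methyl)deca-2,4-dien-2-yl]-3-[(1E,3E,5S,6R)-5-{[tert-butyl(dimethyl)silyl]oxy}-2,6-dimethyl-7-oxoocta-1,3-dienyl]-4-methyloxolan-2-one | CCCC[C@@H](CO[Si](C)(C)C(C)(C)C)/C=C/C=C(\C)[C@H]1OC(=O)[C@@H](/C=C(C)/C=C/[C@H](O[Si](C)(C)C(C)(C)C)[C@@H](C)C(C)=O)[C@@H]1C | intermediate
34 | CNP0187795.2, (3S,4S,5S)-5-[(2E,4E,6R)-6-(hydroxymethyl)deca-2,4-dien-2-yl]-3-[(1E,3E,5S,6R)-5-hydroxy-2,6-dimethyl-7-oxoocta-1,3-dienyl]-4-methyloxolan-2-one | CCCC[C@H](/C=C/C=C(\C)[C@H]1OC(=O)[C@@H](/C=C(C)/C=C/[C@H](O)[C@@H](C)C(C)=O)[C@@H]1C)CO | target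

**Summary**
Total step count: 22.
Longest linear sequence: 10 steps (10 → steps 6–11, 12, 20, 21, 22; equally 19 → steps 13–19, 20, 21, 22).

Steps most likely to fail:

Step 20. Transmetalation and reductive elimination at the hindered secondary zinc enolate may be slow. Proton transfer from the more acidic product to unreacted enolate may then move the C3 alkene into conjugation with the lactone. Once the iodide is consumed, zerovalent palladium may also ionise the dienylic C5–O bond of the lactone. The fallback reverses the polarity at C3 and sets out from 18 and 29. Lactone 18 is enolised (LiN(SiMe3)2, THF, −78 °C) and brominated with N-bromosuccinimide to the α-bromo lactone F1, whose C3 epimers need not be separated. Iodide 29 is taken through iodine–lithium exchange (t-BuLi, Et2O, −78 °C) and ZnCl2 to the alkenylzinc chloride F2. A nickel-catalysed Negishi-type coupling of the secondary α-bromo carbonyl compound with the alkenylzinc (NiCl2·glyme, 2,2′-bipyridine-type ligand, THF/DMA, 0 °C → rt) then joins F1 and F2. The C3 radical should be captured anti to the C4 methyl, and the route is rejoined at 32.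

Step 5. Complexation of Me3Al by the lactone carbonyl may slow the carbometalation, and methyl transfer to the carbonyl or Lewis-acid opening at the propargylic C5–O bond may compete. The fallback removes the carbonyl before the organoaluminium step and sets out from 7. Reduction with i-Bu2AlH (CH2Cl2, −78 °C) gives the lactol F3, and MeOH/PPTS converts it into the methyl acetal F4. The same methylalumination–iodination (Me3Al, Cp2ZrCl2; I2) then gives the iodoalkene acetal F5. Oxidation of the cyclic acetal with CrO3/aq. H2SO4 in acetone restores the lactone and rejoins the route at 9.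

Step 4. K2CO3 in methanol may open the lactone to an unstable α-hydroxy aldehyde and may epimerise C5 before homologation is complete. The fallback avoids alkoxide altogether and sets out from 6. CBr4/PPh3 (CH2Cl2, 0 °C) gives the 1,1-dibromoalkene F6. Pd(PPh3)4-catalysed hydrogenolysis with Bu3SnH removes the bromine trans to the ring and gives the (Z)-bromoalkene F7. Bu4NF in DMF eliminates HBr and rejoins the route at 7.

Further compounds
F1 | step 20 | (4R,5S)-3-bromo-5-[(2E,4E,6R)-6-({[tert-butyl(dimethyl)silyl]oxy}methyl)deca-2,4-dien-2-yl]-4-methyloxolan-2-one (C3 epimers) | CCCC[C@@H](CO[Si](C)(C)C(C)(C)C)/C=C/C=C(\C)[C@H]1OC(=O)C(Br)[C@@H]1C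
F2 | step 20 | chloro[(1E,3E,5S,6R)-5-{[tert-butyl(dimethyl)silyl]oxy}-7,7-dimethoxy-2,6-dimethylocta-1,3-dienyl]zinc | Cl[Zn]/C=C(C)/C=C/[C@H](O[Si](C)(C)C(C)(C)C)[C@@H](C)C(C)(OC)OC
F3 | step 5 | (4S,5S)-5-ethynyl-4-methyloxolan-2-ol (anomers) | C#C[C@H]1OC(O)C[C@@H]1C
F4 | step 5 | (2S,3S)-2-ethynyl-5-methoxy-3-methyloxolane (anomers) | C#C[C@H]1OC(OC)C[C@@H]1C
F5 | step 5 | (2S,3S)-2-[(E)-1-iodoprop-1-en-2-yl]-5-methoxy-3-methyloxolane (anomers) | I/C=C(\C)[C@H]1OC(OC)C[C@@H]1C
F6 | step 4 | (4S,5S)-5-(2,2-dibromoethenyl)-4-methyloxolan-2-one | BrC(Br)=C[C@H]1OC(=O)C[C@@H]1C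
F7 | step 4 | (4S,5S)-5-[(Z)-2-bromoethenyl]-4-methyloxolan-2-one | Br/C=C\[C@H]1OC(=O)C[C@@H]1C
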